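Turn every reading into a fraction of the charge before arguing about these flasks.

all flasks: enzyme 0.15 µM
- birch: starting material 0.014 M (fed, over 5.0 d); solid second substrate 10 mM; run made earlier; the fed solution adds 0.20 times the starting volume
- alder: starting material 0.047 M (fed, over 5.0 d); solid second substrate 10 mM; run made earlier; the fed solution adds 0.20 times the starting volume
- dawn: starting material 0.030 M; solid second substrate 10.0 mM; everything together at the start, the whole solution of starting material included, so that from the start the volume is larger by 0.20 times the starting volume; time 6.0 d
- spring: starting material 0.010 M (fed, over 5.0 d); solid second substrate 10.0 mM; the fed solution adds 0.20 times the starting volume; time 6.0 d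

| birch: time / d | birch: target / % | alder: time / d | alder: target / % |
|---|---|---|---|
| 1.04 | 0.5 | 0.500 | 0 |
| 2.00 | 1.1 | 1.67 | 0.4 |
| 3.00 | 3.1 | 2.50 | 1.6 |
| 4.00 | 6.3 | 4.00 | 3.2 |

(scatter of a reading: 0.3 percentage points)

- every charge counts on the volume at the start, and the solution that is fed holds the whole dose
- at the start none of the solid second substrate is in solution
- percentages count the whole charge, also what has not yet gone in

- which of the two ends with the higher amount of target, in percent of the starting material charged ("neither" if they lie within 2 percentage points) (dawn / spring / neither)
- target at the end, in percent of the starting material charged, dawn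
- target at the end, in percent of the starting material charged, spring

Two chemists read the earlier runs differently. The first holds the rate pseudo-first-order in starting material. The fraction made then follows the exposure, the time integral of the fraction of the charge that has gone in. While a steady feed runs, exposure is half the squared time over the dosing time. So birch had 1.60 d at 4.00 d, and its 6.3 % gives 0.0394 d⁻¹. Dawn's exposure is 6.0 d and spring's is 3.50 d. This view therefore gives dawn 23.6 % and spring 13.8 %.

The second chemist holds the rate zero-order past a lag. The quantity is the ceiling rate, the target made per day per starting volume whatever the starting material stands at. Alder's last two readings give 0.501 mM d⁻¹, and their line meets zero at 1.00 d. Integrated, the fraction made is the ceiling rate times the time past the lag, over the charge. Dawn gets 8.35 %. The same line gives spring 25.1 %, an upper mark of this view and not a forecast.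

The readings test both views. At 4.00 d, birch's reading is 1.97 times alder's. Equal exposure asks for one, and the ceiling asks for the charge ratio, 3.36. The reading lies between them.

The forecast takes the ceiling side: “the rate nearly saturates in starting material”. It gives dawn 9.5 %, higher than my line, spring 15 %, and spring ahead.

The flask gives dawn 10.5 % and spring 14.9 %, so spring ends higher, as the forecast said. The exposure view keeps its region at equal charge: spring's feed with dawn's 0.030 M ends at 8.73 %, lower than dawn. Spring's end is worth 2.97 d of running at the ceiling rate, out of 5.00 d past the lag.

    starting material → decomposition product (k = 1.40 × 10⁻⁸ s⁻¹)
    ternary complex → enzyme + target (k = 0.200 s⁻¹)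
    second substrate + starting complex ⇌ ternary complex (K = 130 M⁻¹, k = 6000 M⁻¹ s⁻¹)
    starting material + enzyme ⇌ starting complex (K = 53.0 M⁻¹, k = 210 M⁻¹ s⁻¹)
    solid second substrate ⇌ second substrate, rate k5*(cs5 - [second substrate]) while solid is left; crystals form when [second substrate] > cs5 (solubility = 8.20 mM, k = 3.50 × 10⁻⁶ s⁻¹)

Take dawn with 0.075 M of starting material. The ceiling line gives 3.34 %, and the computed end is 5.20 %, lower than dawn.

(The readings were generated by integration for an exercise; the scatter is artificial.)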